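Numbering used throughout: chain carbons C1 (alkyne CH) to C15 (ethyl CH3); ring A = O, C3, C4, C5, C6; ring B = O, C4, C5, C6, C7; ring C = O, C9, C10, C11, C12, C13. Compound numbers are those of the steps below.

## The problem

Target 28 is a C15 chain folded into three ether rings. Rings A and B share C4, C5 and C6 and form a 2,5-dioxabicyclo[2.2.1]heptane, which is joined through the brominated carbon C8 to an all-equatorial 3,5-dibromo-6-ethyloxane (ring C). There are nine stereocentres, (3S,4S,6S,7S,8R,9S,10S,12R,13S) in chain numbering, and they fall into two groups that cannot relay to each other: C3–C8 on the bicycle side and C9–C13 on ring C. The synthesis therefore has to be convergent, from two enantiopure halves. Within each half relay is possible: C9 can set C10 (anti opening of an epoxide) and then C12/C13 (anti addition across an E alkene in a chair); C3 can set C6 and then C4; the C4 hydroxyl together with a Z C7=C8 alkene can set C7 and C8 in one anti addition. Three secondary bromides must survive everything done after they are made: the C8 bromide sits between two ether carbons and is prone to elimination, and all three are at risk from strong bases, hydride at elevated temperature and halogen–metal exchange. The terminal alkyne needs masking. The feature that opens the key step is ring A itself: a cis-2,5-disubstituted oxolane oxygenated at C4 next to C3, which is the retron of an oxolan-3-one and hence of a 4-methylidene-1,3-dioxolane in which C6 is an acetal carbon. With C7–C8 kept as an alkyne, the same unit stabilises the oxocarbenium ion at C6 and later becomes the Z alkene needed for ring B.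

## Retrosynthesis

**28 ⇒ 27 ⇒ 26.** After removal of the alkyne silyl group (27), ring B is opened by cutting O–C7 and C8–Br together, which leads to the Z alkenol 26. The alternative cut of ring B at O–C4 would require C7–OH and C8–Br to be installed separately with defined regiochemistry. The bromoetherification cut lets the Z geometry and anti addition fix the C7/C8 relationship in one step, and removes two stereocentres, one ring and one bromine. The forward reaction must close in the 5-exo mode at C7 and on the exo face.

**26 ⇒ 25 ⇒ 24.** The Z alkene is traced to the C7≡C8 alkyne (25) and the C4 alcohol to the ketone 24. The alkyne is kept to this point because the key step needs it. The forward steps must discriminate the internal alkyne from the silylated one and deliver hydride to the face of ring A opposite both alkynyl groups.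

**24 ⇒ 22 (key).** The C5–C6 bond is cut, so that ring A unfolds to the enol acetal 22, in which the two halves are held only by the acetal at C6. Cutting O–C6 or O–C3 instead would call for an acyclic triad of stereocentres and an etherification between two secondary propargylic carbons. The chosen cut makes fragment union a simple acetalisation and turns C–C bond formation into an intramolecular recombination. 22 has one ring-forming C–C bond and one controlled stereocentre fewer. The forward reaction must give the cis-2,5 ketone without epimerising C3.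

**22 ⇒ 21 ⇒ 19 + 13.** The exocyclic methylene is traced to the lactone carbonyl of dioxolanone 21, and the two acetal C–O bonds to the hydroxy acid 19 and the ynal 13. This is the point of convergence. The acetal configuration need not be controlled, because it is erased in the key step.

**13 ⇒ 11 ⇒ 10 ⇒ 9 ⇒ 8.** C6 and C7 are removed one at a time (formylation of an acetylide; dibromo-olefination of aldehyde 10), which leads back to the primary alcohol 9 and its silyl ether 8. Building the alkyne after ring C avoids carrying a propargylic epoxide or ynal through the bromination steps. The forward steps must not touch the two ring bromides or the C9 stereocentre.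

**8 ⇒ 7.** Ring C is opened at O–C13 and C12–Br, giving the bromohydrin 7 with an E C12=C13 alkene. This cut again sets two stereocentres by one anti addition and gives the all-equatorial ring through a chair. The competing cut, invertive bromination of a preformed oxane diol, costs several more steps. The forward reaction must close 6-endo.

**7 ⇒ 6 ⇒ 5 ⇒ 4.** The C10–Br bond is traced to C3-selective bromide opening of the epoxy alcohol 5 (via diol 6), and the epoxide to the dienol 4. One catalytic asymmetric step sets C9 and, after inversion, C10. The isolated alkene must be left alone.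

**4 ⇒ 3 ⇒ 1.** The C9=C10 alkene is cut by a Wittig disconnection to the ester 3 and then to (E)-hex-3-en-1-ol 1, which supplies C10–C15 with the E alkene already in place.

**19 ⇒ 18 ⇒ 17 ⇒ 15 ⇒ 14.** The acid is traced to the diol 18, its acetonide 17, the dibromo-olefin 15 and (R)-glyceraldehyde acetonide 14, whose stereocentre becomes C3. The chiral pool was preferred to asymmetric alkynylation of a glyoxylate because it leaves no doubt about the configuration at C3.

## Roads not taken

All three alternatives put their key step into ring C and would still need the fragment union and rings A and B; they are therefore compared with steps 1–6 of the chosen plan.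

**Alternative 1:** the cut is O–C9 of ring C, with a furan as a latent 1,4-dicarbonyl. In the forward sense the furyl carbinol A1 undergoes bromide-mediated anodic oxidation in aqueous solvent and recloses to the pyranone hemiketal A2, with C13 set by the carbinol alone. Its merits are a cheap furan feedstock, a reagent-free oxidation and an oxane ring that forms with no regiochemical doubt; in that last respect it is better than step 6 of the chosen plan. Its weakness for this target is what follows A2. The hemiketal at C9 must be reduced to the 2,6-cis ether, the C12 ketone and the C10=C11 enone must each be turned into an axial alcohol, and both bromides then have to be introduced by invertive displacement next to ether carbons, where elimination competes. The chosen plan sets against this a shorter ring C in which both C–Br bonds arise directly by anti additions, at the price of the regiochemical risk in step 6.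

**Alternative 2:** the cut is C9–C10, made by ring contraction. The dioxanone A3 is enolised and silylated, and the Ireland–Claisen rearrangement through a boat transition state gives the dihydropyran acid A4 with C8 as the carboxyl group. Its strength is the 2,6-cis relationship, which is fixed by the transition state, and a C8 handle at the acid level; on the cis relationship it is at least as secure as the chair closure of step 6. Its weakness is that A4 holds an alkene at C11=C12 and an ether at C10: C12 needs a regioselective hydration and then invertive bromination, C10 needs deprotection and invertive bromination, and A3 itself takes several steps. The chosen plan is shorter and never needs a displacement on the ring.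

**Alternative 3:** the cut is O–C13/C12–Br, made by ring expansion. The oxolane carbinol A5 is triflated in the presence of Bu4NBr; the ring oxygen displaces the leaving group and bromide opens the oxonium ion at C12 to give A6, the tert-butyldiphenylsilyl analogue of 8. This road is more reliable than step 6, because the 5-exo closure that leads to A5 is the intrinsically favoured mode and the expansion is stereospecific (two inversions). Its cost is two to three extra steps (asymmetric epoxidation, cyclisation, triflation of a hindered carbinol) and possible bromide attack at C13 that returns an oxolane. The chosen plan takes the one-step bromoetherification and keeps this road as the fallback for step 6.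

Key step: step 17

Remark on the chemistry: the target is taken as the single enantiomer encoded by the given structure, (3S,4S,6S,7S,8R,9S,10S,12R,13S) in chain numbering, and (R)-2,2-dimethyl-1,3-dioxolane-4-carbaldehyde 14 is taken as a commercial material. The CIP descriptor at C9 changes from R in the fragments to S in 27 and 28 only because C8 acquires bromine; the configuration does not change.

## Route

Step 1
Reactants: 1 (E)-hex-3-en-1-ol
Product: 3 ethyl (2E,5E)-octa-2,5-dienoate, via (E)-hex-3-enal 2 (not isolated)
Conditions: Dess–Martin periodinane, NaHCO3, CH2Cl2, 0 °C to rt; then Ph3P=CHCO2Et, rt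
Reagents that add atoms: ethyl (triphenylphosphoranylidene)acetate, CCOC(=O)C=P(c1ccccc1)(c1ccccc1)c1ccccc1
Why: Buffered Dess–Martin oxidation gives the β,γ-unsaturated aldehyde without base, and trapping it in the same flask by Wittig olefination with the stabilised ylide prevents conjugation of 2; the stabilised ylide should give the 2E ester and leaves the 5E alkene untouched.

Step 2
Reactants: 3 ethyl (2E,5E)-octa-2,5-dienoate
Product: 4 (2E,5E)-octa-2,5-dien-1-ol
Conditions: iBu2AlH, CH2Cl2, −78 °C; aq. KNaC4H4O6
Reagents that add atoms: none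
Why: 1,2-Reduction of an enoate by iBu2AlH at low temperature gives the allylic alcohol without conjugate reduction or alkene migration.

Step 3
Reactants: 4 (2E,5E)-octa-2,5-dien-1-ol
Product: 5 [(2R,3R)-3-[(2E)-pent-2-en-1-yl]oxiran-2-yl]methanol
Conditions: Ti(OiPr)4 (cat.), D-(−)-diethyl tartrate (cat.), tBuOOH, 4 Å MS, CH2Cl2, −20 °C
Reagents that add atoms: tert-butyl hydroperoxide, CC(C)(C)OO
Why: Sharpless asymmetric epoxidation acts only on the allylic alkene; with the D-(−)-tartrate the oxygen is delivered to the face that gives the (2R,3R) epoxide, which sets C9 and, provisionally, C10.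

Step 4
Reactants: 5 [(2R,3R)-3-[(2E)-pent-2-en-1-yl]oxiran-2-yl]methanol
Product: 6 (2R,3S,5E)-3-bromooct-5-ene-1,2-diol
Conditions: Ti(OiPr)4, Et2NH·HBr, CH2Cl2, rt
Reagents that add atoms: diethylammonium bromide, CC[NH2+]CC.[Br-]
Why: Titanium-mediated opening of a 2,3-epoxy alcohol delivers the nucleophile to C3 of the titanium-bound epoxy alkoxide, so bromide should enter at C10 with inversion while the C9–O bond is retained, giving the anti bromohydrin; an ammonium bromide is used as the halide source because it does not attack the C12=C13 alkene.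

Step 5
Reactants: 6 (2R,3S,5E)-3-bromooct-5-ene-1,2-diol
Product: 7 (2R,3S,5E)-3-bromo-1-{[tri(propan-2-yl)silyl]oxy}oct-5-en-2-ol
Conditions: iPr3SiCl, imidazole, CH2Cl2, 0 °C
Reagents that add atoms: chlorotri(propan-2-yl)silane, CC(C)[Si](Cl)(C(C)C)C(C)C
Why: The bulky silyl chloride silylates the primary hydroxyl selectively; the hindered silyl ether oxygen should not compete as a nucleophile in step 6, and the weak base does not reclose the epoxide.

Step 6
Reactants: 7 (2R,3S,5E)-3-bromo-1-{[tri(propan-2-yl)silyl]oxy}oct-5-en-2-ol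
Product: 8 {[(2R,3S,5R,6S)-3,5-dibromo-6-ethyloxan-2-yl]methoxy}tri(propan-2-yl)silane
Conditions: N-bromosuccinimide, MeCN, 0 °C to rt, dark
Reagents that add atoms: N-bromosuccinimide, O=C1CCC(=O)N1Br
Why: Bromoetherification: the C9 hydroxyl opens the bromonium ion of the E alkene at C13 through a chair in which the silyloxymethyl group, the C10 bromide and the ethyl group are all equatorial, so anti addition sets C12–Br trans to the ethyl group and C13 cis to C9. Attack at C13 rather than C12 (6-endo rather than 5-exo) is expected to be helped by the electron-withdrawing C10 bromide, which disfavours positive charge at the nearer carbon C12.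

Step 7
Reactants: 8 {[(2R,3S,5R,6S)-3,5-dibromo-6-ethyloxan-2-yl]methoxy}tri(propan-2-yl)silane
Product: 9 [(2R,3S,5R,6S)-3,5-dibromo-6-ethyloxan-2-yl]methanol
Conditions: Bu4NF, AcOH, THF, 0 °C to rt
Reagents that add atoms: none
Why: Fluoride cleaves the primary silyl ether; buffering with acetic acid keeps the medium non-basic, and the equatorial ring bromides have no anti-periplanar hydrogen for elimination.

Step 8
Reactants: 9 [(2R,3S,5R,6S)-3,5-dibromo-6-ethyloxan-2-yl]methanol
Product: 10 (2R,3S,5R,6S)-3,5-dibromo-6-ethyloxane-2-carbaldehyde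
Conditions: Dess–Martin periodinane, NaHCO3, CH2Cl2, 0 °C
Reagents that add atoms: none
Why: Dess–Martin oxidation is non-basic, so the α-alkoxy aldehyde should form without epimerisation at C9 or loss of HBr across C9–C10; the aldehyde is used at once.

Step 9
Reactants: 10 (2R,3S,5R,6S)-3,5-dibromo-6-ethyloxane-2-carbaldehyde
Product: 11 (2R,3S,5R,6S)-3,5-dibromo-2-(2,2-dibromoethenyl)-6-ethyloxane
Conditions: CBr4, PPh3, CH2Cl2, 0 °C
Reagents that add atoms: carbon tetrabromide, BrC(Br)(Br)Br
Why: First stage of the Corey–Fuchs homologation: the dibromomethylene ylide olefinates the aldehyde under neutral conditions and adds C7.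

Step 10
Reactants: 11 (2R,3S,5R,6S)-3,5-dibromo-2-(2,2-dibromoethenyl)-6-ethyloxane
Product: 13 3-[(2R,3S,5R,6S)-3,5-dibromo-6-ethyloxan-2-yl]prop-2-ynal, via lithium acetylide 12 (not isolated)
Conditions: nBuLi (2.1 equiv), THF, −78 °C; DMF; reverse quench into aq. KH2PO4
Reagents that add atoms: N,N-dimethylformamide, CN(C)C=O
Why: Second stage of the Corey–Fuchs reaction: bromine–lithium exchange at the vinylic dibromide, rearrangement to the lithium acetylide and formylation with DMF add C6. Exchange at the secondary ring bromides is thermodynamically uphill for nBuLi and slow at −78 °C, and the buffered reverse quench keeps dimethylamine from adding to the ynal.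

Step 11
Reactants: 14 (4R)-2,2-dimethyl-1,3-dioxolane-4-carbaldehyde
Product: 15 (4S)-4-(2,2-dibromoethenyl)-2,2-dimethyl-1,3-dioxolane
Conditions: CBr4, PPh3, CH2Cl2, 0 °C
Reagents that add atoms: carbon tetrabromide, BrC(Br)(Br)Br
Why: Corey–Fuchs dibromo-olefination under neutral conditions leaves the α-stereocentre (the future C3) untouched; the descriptor changes from R to S only through priorities.

Step 12
Reactants: 15 (4S)-4-(2,2-dibromoethenyl)-2,2-dimethyl-1,3-dioxolane
Product: 17 {[(4S)-2,2-dimethyl-1,3-dioxolan-4-yl]ethynyl}tri(propan-2-yl)silane, via lithium acetylide 16 (not isolated)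
Conditions: nBuLi (2.1 equiv), THF, −78 °C; iPr3SiOTf, −78 °C to rt
Reagents that add atoms: tri(propan-2-yl)silyl trifluoromethanesulfonate, CC(C)[Si](OS(=O)(=O)C(F)(F)F)(C(C)C)C(C)C
Why: The acetylide formed in the second Corey–Fuchs stage is silylated in the same flask; the silyl triflate is used because the chloride reacts sluggishly with acetylides.

Step 13
Reactants: 17 {[(4S)-2,2-dimethyl-1,3-dioxolan-4-yl]ethynyl}tri(propan-2-yl)silane
Product: 18 (2S)-4-[tri(propan-2-yl)silyl]but-3-yne-1,2-diol
Conditions: AcOH/H2O (4:1), 40 °C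
Reagents that add atoms: none
Why: Acid hydrolysis of the acetonide; the hindered alkynylsilane and the propargylic stereocentre are stable to aqueous acetic acid.

Step 14
Reactants: 18 (2S)-4-[tri(propan-2-yl)silyl]but-3-yne-1,2-diol
Product: 19 (2S)-2-hydroxy-4-[tri(propan-2-yl)silyl]but-3-ynoic acid
Conditions: TEMPO (cat.), PhI(OAc)2, MeCN/H2O, rt
Reagents that add atoms: water, O
Why: Oxoammonium-mediated oxidation is selective for the primary alcohol and, in aqueous acetonitrile, carries the aldehyde hydrate on to the acid; the secondary propargylic hydroxyl reacts much more slowly.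

Step 15
Reactants: 19 (2S)-2-hydroxy-4-[tri(propan-2-yl)silyl]but-3-ynoic acid; 13 3-[(2R,3S,5R,6S)-3,5-dibromo-6-ethyloxan-2-yl]prop-2-ynal
Product: 21 (2S,5S)-2-{[(2R,3S,5R,6S)-3,5-dibromo-6-ethyloxan-2-yl]ethynyl}-5-{[tri(propan-2-yl)silyl]ethynyl}-1,3-dioxolan-4-one, via bis(trimethylsilyl) derivative 20 (not isolated)
Conditions: (Me3Si)2NH, CH2Cl2, rt, evaporate; then 13, Me3SiOTf (cat.), CH2Cl2, −78 °C
Reagents that add atoms: none
Why: Silyl triflate-catalysed acetalisation of the bis-silylated hydroxy acid with the aldehyde gives the dioxolanone under aprotic conditions that spare C3 and the ynal; the cis acetal is the expected kinetic product, and its epimer is equally usable because the acetal centre is erased in step 17.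

Step 16
Reactants: 21 (2S,5S)-2-{[(2R,3S,5R,6S)-3,5-dibromo-6-ethyloxan-2-yl]ethynyl}-5-{[tri(propan-2-yl)silyl]ethynyl}-1,3-dioxolan-4-one
Product: 22 (2S,5S)-2-{[(2R,3S,5R,6S)-3,5-dibromo-6-ethyloxan-2-yl]ethynyl}-4-methylidene-5-{[tri(propan-2-yl)silyl]ethynyl}-1,3-dioxolane
Conditions: Cp2TiMe2, toluene, 65 °C, dark
Reagents that add atoms: dimethyltitanocene, C[Ti](C)(C1C=CC=C1)C1C=CC=C1
Why: Petasis methylenation: the thermally generated titanium methylidene converts the lactone carbonyl into the exocyclic enol ether under non-acidic, non-basic conditions that the acetal, C3 and the bromides tolerate. The silylated alkyne and the internal alkyne, branched at both propargylic carbons, are expected to react more slowly with the methylidene than the carbonyl group.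

Step 17
Reactants: 22 (2S,5S)-2-{[(2R,3S,5R,6S)-3,5-dibromo-6-ethyloxan-2-yl]ethynyl}-4-methylidene-5-{[tri(propan-2-yl)silyl]ethynyl}-1,3-dioxolane
Product: 24 (2S,5S)-5-{[(2R,3S,5R,6S)-3,5-dibromo-6-ethyloxan-2-yl]ethynyl}-2-{[tri(propan-2-yl)silyl]ethynyl}oxolan-3-one, via oxocarbenium aluminium enolate 23 (not isolated)
Conditions: Me2AlCl, CH2Cl2, −78 °C
Reagents that add atoms: none
Why: Me2AlCl binds the enol ether oxygen of 22 and cleaves the C6–O acetal bond, giving the alkynyl-stabilised oxocarbenium ion at C6 tethered through O–C3 to the aluminium enolate C4(OAl)=C5 (23). The enolate carbon C5 then adds to C6, forming the C5–C6 bond and ring A (O, C3, C4, C5, C6) as the C4 ketone; this is the Petasis–Ferrier rearrangement, known for 4-methylidene-1,3-dioxolanes (giving cis-2,5-oxolan-3-ones) and for the homologous enol acetals of 1,3-dioxan-4-ones. The closure is 5-(enolendo)-endo-trig, the mode this rearrangement follows because the short tether holds the enolate and oxocarbenium carbons within bonding distance. The new stereocentre C6 is controlled by C3: in the envelope transition state both alkynyl groups sit pseudo-equatorial, which places them cis on ring A. Because the acetal carbon is planar in 23, both acetal epimers of 22 converge on the same product. The step needs cis-2,5 selectivity and retention at C3; the first rests on the envelope preference, the second on the low temperature, the absence of base and a cold quench before the α-alkynyl ketone can enolise. Attack of C5 at C6 rather than at the remote alkyne carbon C8 is expected because only the former gives a five-membered ring. The ring C bromides, the ring C ether and the silylalkyne are spectators toward the mild Lewis acid at −78 °C.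

Step 18
Reactants: 24 (2S,5S)-5-{[(2R,3S,5R,6S)-3,5-dibromo-6-ethyloxan-2-yl]ethynyl}-2-{[tri(propan-2-yl)silyl]ethynyl}oxolan-3-one
Product: 25 (2S,3S,5S)-5-{[(2R,3S,5R,6S)-3,5-dibromo-6-ethyloxan-2-yl]ethynyl}-2-{[tri(propan-2-yl)silyl]ethynyl}oxolan-3-ol
Conditions: LiBH(sBu)3, THF, −78 °C
Reagents that add atoms: none
Why: The bulky hydride attacks the ketone from the face of ring A opposite the two cis alkynyl groups, so the C4 hydroxyl ends up cis to both (all-cis oxolane); at −78 °C the reagent neither displaces the secondary bromides nor enolises C3.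

Step 19
Reactants: 25 (2S,3S,5S)-5-{[(2R,3S,5R,6S)-3,5-dibromo-6-ethyloxan-2-yl]ethynyl}-2-{[tri(propan-2-yl)silyl]ethynyl}oxolan-3-ol
Product: 26 (2S,3S,5S)-5-{(Z)-2-[(2R,3S,5R,6S)-3,5-dibromo-6-ethyloxan-2-yl]ethenyl}-2-{[tri(propan-2-yl)silyl]ethynyl}oxolan-3-ol
Conditions: H2 (1 atm), Pd/CaCO3 poisoned with Pb(OAc)2, quinoline, EtOAc, rt
Reagents that add atoms: none
Why: Lindlar semihydrogenation adds hydrogen syn to the C7≡C8 alkyne and stops at the Z alkene; the alkyne capped by the bulky silyl group is reduced much more slowly, and alkyl bromides are inert to the poisoned catalyst.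

Step 20
Reactants: 26 (2S,3S,5S)-5-{(Z)-2-[(2R,3S,5R,6S)-3,5-dibromo-6-ethyloxan-2-yl]ethenyl}-2-{[tri(propan-2-yl)silyl]ethynyl}oxolan-3-ol
Product: 27 tri(propan-2-yl){[(1S,3S,4S,6S)-3-{(R)-bromo[(2S,3S,5R,6S)-3,5-dibromo-6-ethyloxan-2-yl]methyl}-2,5-dioxabicyclo[2.2.1]heptan-6-yl]ethynyl}silane
Conditions: N-bromosuccinimide, MeCN, 0 °C, dark
Reagents that add atoms: N-bromosuccinimide, O=C1CCC(=O)N1Br
Why: Bromoetherification: the C4 hydroxyl, cis to the alkenyl group on ring A, opens the bromonium ion at C7 in the 5-exo mode and closes ring B. Anti addition across the Z alkene fixes the C7/C8 relationship; C8 is expected on the exo face because the rotamer that minimises allylic strain keeps C9 away from the endo alkynyl group at C3, which gives 7S and 8R.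

Step 21
Reactants: 27 tri(propan-2-yl){[(1S,3S,4S,6S)-3-{(R)-bromo[(2S,3S,5R,6S)-3,5-dibromo-6-ethyloxan-2-yl]methyl}-2,5-dioxabicyclo[2.2.1]heptan-6-yl]ethynyl}silane
Product: 28 (1S,3S,4S,6S)-3-{(R)-bromo[(2S,3S,5R,6S)-3,5-dibromo-6-ethyloxan-2-yl]methyl}-6-ethynyl-2,5-dioxabicyclo[2.2.1]heptane
Conditions: Bu4NF, AcOH, THF, 0 °C
Reagents that add atoms: none
Why: Fluoride cleaves the alkynyl C–Si bond; buffering with acetic acid and the low temperature are chosen so that the C8 bromide, flanked by two ether carbons, does not eliminate.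

## Compound list

1 | (E)-hex-3-en-1-ol | CC/C=C/CCO | starting material
2 | (E)-hex-3-enal | CC/C=C/CC=O | intermediate
3 | ethyl (2E,5E)-octa-2,5-dienoate | CCOC(=O)/C=C/C/C=C/CC | intermediate
4 | (2E,5E)-octa-2,5-dien-1-ol | OC/C=C/C/C=C/CC | intermediate
5 | [(2R,3R)-3-[(2E)-pent-2-en-1-yl]oxiran-2-yl]methanol | OC[C@H]1O[C@@H]1C/C=C/CC | intermediate
6 | (2R,3S,5E)-3-bromooct-5-ene-1,2-diol | OC[C@@H](O)[C@@H](Br)C/C=C/CC | intermediate
7 | (2R,3S,5E)-3-bromo-1-{[tri(propan-2-yl)silyl]oxy}oct-5-en-2-ol | CC(C)[Si](C(C)C)(C(C)C)OC[C@@H](O)[C@@H](Br)C/C=C/CC | intermediate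
8 | {[(2R,3S,5R,6S)-3,5-dibromo-6-ethyloxan-2-yl]methoxy}tri(propan-2-yl)silane | CC(C)[Si](C(C)C)(C(C)C)OC[C@H]1O[C@@H](CC)[C@H](Br)C[C@@H]1Br | intermediate
9 | [(2R,3S,5R,6S)-3,5-dibromo-6-ethyloxan-2-yl]methanol | OC[C@H]1O[C@@H](CC)[C@H](Br)C[C@@H]1Br | intermediate
10 | (2R,3S,5R,6S)-3,5-dibromo-6-ethyloxane-2-carbaldehyde | O=C[C@H]1O[C@@H](CC)[C@H](Br)C[C@@H]1Br | intermediate
11 | (2R,3S,5R,6S)-3,5-dibromo-2-(2,2-dibromoethenyl)-6-ethyloxane | BrC(Br)=C[C@H]1O[C@@H](CC)[C@H](Br)C[C@@H]1Br | intermediate
12 | lithium [(2R,3S,5R,6S)-3,5-dibromo-6-ethyloxan-2-yl]acetylide | [Li]C#C[C@H]1O[C@@H](CC)[C@H](Br)C[C@@H]1Br | intermediate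
13 | 3-[(2R,3S,5R,6S)-3,5-dibromo-6-ethyloxan-2-yl]prop-2-ynal | O=CC#C[C@H]1O[C@@H](CC)[C@H](Br)C[C@@H]1Br | intermediate
14 | (4R)-2,2-dimethyl-1,3-dioxolane-4-carbaldehyde | O=C[C@H]1COC(C)(C)O1 | starting material
15 | (4S)-4-(2,2-dibromoethenyl)-2,2-dimethyl-1,3-dioxolane | BrC(Br)=C[C@H]1COC(C)(C)O1 | intermediate
16 | lithium [(4S)-2,2-dimethyl-1,3-dioxolan-4-yl]acetylide | [Li]C#C[C@H]1COC(C)(C)O1 | intermediate
17 | {[(4S)-2,2-dimethyl-1,3-dioxolan-4-yl]ethynyl}tri(propan-2-yl)silane | CC(C)[Si](C(C)C)(C(C)C)C#C[C@H]1COC(C)(C)O1 | intermediate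
18 | (2S)-4-[tri(propan-2-yl)silyl]but-3-yne-1,2-diol | CC(C)[Si](C(C)C)(C(C)C)C#C[C@H](O)CO | intermediate
19 | (2S)-2-hydroxy-4-[tri(propan-2-yl)silyl]but-3-ynoic acid | CC(C)[Si](C(C)C)(C(C)C)C#C[C@H](O)C(=O)O | intermediate
20 | trimethylsilyl (2S)-2-[(trimethylsilyl)oxy]-4-[tri(propan-2-yl)silyl]but-3-ynoate | CC(C)[Si](C(C)C)(C(C)C)C#C[C@H](O[Si](C)(C)C)C(=O)O[Si](C)(C)C | intermediate
21 | (2S,5S)-2-{[(2R,3S,5R,6S)-3,5-dibromo-6-ethyloxan-2-yl]ethynyl}-5-{[tri(propan-2-yl)silyl]ethynyl}-1,3-dioxolan-4-one | O=C1O[C@@H](C#C[C@H]2O[C@@H](CC)[C@H](Br)C[C@@H]2Br)O[C@H]1C#C[Si](C(C)C)(C(C)C)C(C)C | intermediate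
22 | (2S,5S)-2-{[(2R,3S,5R,6S)-3,5-dibromo-6-ethyloxan-2-yl]ethynyl}-4-methylidene-5-{[tri(propan-2-yl)silyl]ethynyl}-1,3-dioxolane | C=C1O[C@@H](C#C[C@H]2O[C@@H](CC)[C@H](Br)C[C@@H]2Br)O[C@H]1C#C[Si](C(C)C)(C(C)C)C(C)C | intermediate
23 | ring-opened zwitterion of 22: C6 oxocarbenium ion tethered through O–C3 to the chlorodimethylaluminate enolate C4(OAl)=C5, (3S) | C=C(O[Al-](C)(C)Cl)[C@H](C#C[Si](C(C)C)(C(C)C)C(C)C)[O+]=CC#C[C@H]1O[C@@H](CC)[C@H](Br)C[C@@H]1Br | intermediate
24 | (2S,5S)-5-{[(2R,3S,5R,6S)-3,5-dibromo-6-ethyloxan-2-yl]ethynyl}-2-{[tri(propan-2-yl)silyl]ethynyl}oxolan-3-one | CC(C)[Si](C(C)C)(C(C)C)C#C[C@@H]1O[C@@H](CC1=O)C#C[C@H]2O[C@@H](CC)[C@H](Br)C[C@@H]2Br | intermediate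
25 | (2S,3S,5S)-5-{[(2R,3S,5R,6S)-3,5-dibromo-6-ethyloxan-2-yl]ethynyl}-2-{[tri(propan-2-yl)silyl]ethynyl}oxolan-3-ol | CC(C)[Si](C(C)C)(C(C)C)C#C[C@@H]1O[C@@H](C[C@@H]1O)C#C[C@H]2O[C@@H](CC)[C@H](Br)C[C@@H]2Br | intermediate
26 | (2S,3S,5S)-5-{(Z)-2-[(2R,3S,5R,6S)-3,5-dibromo-6-ethyloxan-2-yl]ethenyl}-2-{[tri(propan-2-yl)silyl]ethynyl}oxolan-3-ol | CC(C)[Si](C(C)C)(C(C)C)C#C[C@@H]1O[C@@H](C[C@@H]1O)/C=C\[C@H]2O[C@@H](CC)[C@H](Br)C[C@@H]2Br | intermediate
27 | tri(propan-2-yl){[(1S,3S,4S,6S)-3-{(R)-bromo[(2S,3S,5R,6S)-3,5-dibromo-6-ethyloxan-2-yl]methyl}-2,5-dioxabicyclo[2.2.1]heptan-6-yl]ethynyl}silane | CC(C)[Si](C(C)C)(C(C)C)C#C[C@@H]1O[C@H]2C[C@@H]1O[C@@H]2[C@@H](Br)[C@H]1O[C@@H](CC)[C@H](Br)C[C@@H]1Br | intermediate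
28 | (1S,3S,4S,6S)-3-{(R)-bromo[(2S,3S,5R,6S)-3,5-dibromo-6-ethyloxan-2-yl]methyl}-6-ethynyl-2,5-dioxabicyclo[2.2.1]heptane; (3S,4S,6S,7S,8R,9S,10S,12R,13S) in chain numbering | C#C[C@@H]1O[C@H]2C[C@@H]1O[C@@H]2[C@@H](Br)[C@H]1O[C@@H](CC)[C@H](Br)C[C@@H]1Br | target

## Step count and least certain steps

Total step count: 21. Longest linear sequence: 17 steps (steps 1–10, then 15–21); the hydroxy acid branch (steps 11–14) joins at step 15.

**Step 17 (key step).** The ion pair may fail to recombine cleanly: the ynal can be lost by fragmentation, a methyl group can be transferred from aluminium to the oxocarbenium carbon, or the weak steric bias of the two slender alkynyl groups can give poor cis selectivity. Enolisation of the product ketone would also erode C3. Fallback: the same C5–C6 bond is made from an acyclic enol silane instead of the cyclic enol acetal. Setting out from 19, addition of methyllithium gives the methyl ketone (3S)-3-hydroxy-5-[tri(propan-2-yl)silyl]pent-4-yn-2-one F1. Kinetic deprotonation on the methyl side and silylation of both oxygens give (3S)-2,3-bis[(trimethylsilyl)oxy]-5-[tri(propan-2-yl)silyl]pent-1-en-4-yne F2. Silyl triflate-catalysed condensation of the silyl ether of F2 with 13 generates the same oxocarbenium ion, which is captured by the enol silane in an intramolecular Mukaiyama aldol addition. The sequence returns to the route at 24 and needs neither the titanium reagent nor the aluminium enolate.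

**Step 6.** Ring closure at the nearer alkene carbon C12 (5-exo) is the usual preference for a 1,2-dialkyl alkene and may outrun the 6-endo closure at C13, because the inductive bias from the C10 bromide is modest. Fallback: setting out from 7, asymmetric epoxidation of the E alkene with the D-fructose-derived dioxirane precursor and KHSO5 gives (2R,3S)-3-bromo-4-[(2R,3R)-3-ethyloxiran-2-yl]-1-{[tri(propan-2-yl)silyl]oxy}butan-2-ol F3. Acid-mediated 5-exo opening then gives the oxolane carbinol (1R)-1-[(2S,4S,5R)-4-bromo-5-({[tri(propan-2-yl)silyl]oxy}methyl)oxolan-2-yl]propan-1-ol F4. Treatment with Tf2O and 2,6-lutidine in the presence of Bu4NBr forms the triflate (1R)-1-[(2S,4S,5R)-4-bromo-5-({[tri(propan-2-yl)silyl]oxy}methyl)oxolan-2-yl]propyl trifluoromethanesulfonate F5; the ring oxygen displaces the triflate at C13 and bromide opens the oxonium ion at C12, both with inversion. The sequence returns to the route at 8.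

**Step 20.** Closure at C8 (6-endo, leading to a dioxabicyclo[2.2.2]octane), attack on the endo face of the alkene, or a slow reaction because of the strain of the forming bicycle are all possible. Fallback: setting out from 26, thiyl-radical isomerisation (PhSSPh, light) gives the E alkenol (2S,3S,5S)-5-{(E)-2-[(2R,3S,5R,6S)-3,5-dibromo-6-ethyloxan-2-yl]ethenyl}-2-{[tri(propan-2-yl)silyl]ethynyl}oxolan-3-ol F6. Reagent-controlled epoxidation (D-fructose-derived dioxirane precursor, KHSO5) gives its (7R,8S)-trans-epoxide F7. Acid-mediated 5-exo opening at C7 by the C4 hydroxyl closes ring B and gives the (8S)-hydroxy analogue of 27, F8. Invertive bromination of F8 with Oct3P and CBr4 installs the C8 bromide and returns to the route at 27.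

**Step 16.** The titanium methylidene may be consumed by cycloaddition with the C7≡C8 alkyne before it reaches the lactone carbonyl, or methylenation may stall. Fallback: the enol ether is made by selenoxide elimination instead of carbonyl olefination. Setting out from 19, addition of (phenylselanyl)methyllithium gives (3S)-3-hydroxy-1-(phenylselanyl)-5-[tri(propan-2-yl)silyl]pent-4-yn-2-one F9, and NaBH4 reduction gives (3S)-1-(phenylselanyl)-5-[tri(propan-2-yl)silyl]pent-4-yne-2,3-diol F10 (both C2 epimers serve). Acetalisation of F10 with 13 gives the (5S)-2-{[(2R,3S,5R,6S)-3,5-dibromo-6-ethyloxan-2-yl]ethynyl}-4-[(phenylselanyl)methyl]-5-{[tri(propan-2-yl)silyl]ethynyl}-1,3-dioxolane F11. Oxidation with H2O2 and syn elimination of the selenoxide, for which only the C4 hydrogen is available, returns to the route at 22 (as both acetal epimers, which converge in step 17).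

## Further compounds

F1 | step 17 | (3S)-3-hydroxy-5-[tri(propan-2-yl)silyl]pent-4-yn-2-one | CC(=O)[C@@H](O)C#C[Si](C(C)C)(C(C)C)C(C)C
F2 | step 17 | (3S)-2,3-bis[(trimethylsilyl)oxy]-5-[tri(propan-2-yl)silyl]pent-1-en-4-yne | C=C(O[Si](C)(C)C)[C@@H](O[Si](C)(C)C)C#C[Si](C(C)C)(C(C)C)C(C)C
F3 | step 6 | (2R,3S)-3-bromo-4-[(2R,3R)-3-ethyloxiran-2-yl]-1-{[tri(propan-2-yl)silyl]oxy}butan-2-ol | CC(C)[Si](C(C)C)(C(C)C)OC[C@@H](O)[C@@H](Br)C[C@H]1O[C@@H]1CC
F4 | step 6 | (1R)-1-[(2S,4S,5R)-4-bromo-5-({[tri(propan-2-yl)silyl]oxy}methyl)oxolan-2-yl]propan-1-ol | CC(C)[Si](C(C)C)(C(C)C)OC[C@H]1O[C@H]([C@H](O)CC)C[C@@H]1Br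
F5 | step 6 | (1R)-1-[(2S,4S,5R)-4-bromo-5-({[tri(propan-2-yl)silyl]oxy}methyl)oxolan-2-yl]propyl trifluoromethanesulfonate | CC(C)[Si](C(C)C)(C(C)C)OC[C@H]1O[C@H]([C@H](OS(=O)(=O)C(F)(F)F)CC)C[C@@H]1Br
F6 | step 20 | (2S,3S,5S)-5-{(E)-2-[(2R,3S,5R,6S)-3,5-dibromo-6-ethyloxan-2-yl]ethenyl}-2-{[tri(propan-2-yl)silyl]ethynyl}oxolan-3-ol | CC(C)[Si](C(C)C)(C(C)C)C#C[C@@H]1O[C@@H](C[C@@H]1O)/C=C/[C@H]2O[C@@H](CC)[C@H](Br)C[C@@H]2Br
F7 | step 20 | (7R,8S)-trans-epoxide of F6 (chain numbering) | CC(C)[Si](C(C)C)(C(C)C)C#C[C@@H]1O[C@@H](C[C@@H]1O)[C@H]2O[C@@H]2[C@H]3O[C@@H](CC)[C@H](Br)C[C@@H]3Br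
F8 | step 20 | (8S)-hydroxy analogue of 27 (hydroxyl in place of the C8 bromine, opposite configuration at C8) | CC(C)[Si](C(C)C)(C(C)C)C#C[C@@H]1O[C@H]2C[C@@H]1O[C@@H]2[C@H](O)[C@H]1O[C@@H](CC)[C@H](Br)C[C@@H]1Br
F9 | step 16 | (3S)-3-hydroxy-1-(phenylselanyl)-5-[tri(propan-2-yl)silyl]pent-4-yn-2-one | O=C(C[Se]c1ccccc1)[C@@H](O)C#C[Si](C(C)C)(C(C)C)C(C)C
F10 | step 16 | (3S)-1-(phenylselanyl)-5-[tri(propan-2-yl)silyl]pent-4-yne-2,3-diol (C2 epimers) | OC(C[Se]c1ccccc1)[C@@H](O)C#C[Si](C(C)C)(C(C)C)C(C)C
F11 | step 16 | (5S)-2-{[(2R,3S,5R,6S)-3,5-dibromo-6-ethyloxan-2-yl]ethynyl}-4-[(phenylselanyl)methyl]-5-{[tri(propan-2-yl)silyl]ethynyl}-1,3-dioxolane (C2 and C4 epimers) | c1ccccc1[Se]CC1OC(C#C[C@H]2O[C@@H](CC)[C@H](Br)C[C@@H]2Br)O[C@H]1C#C[Si](C(C)C)(C(C)C)C(C)C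
A1 | alternative 1 | (1S)-1-[5-({[tert-butyl(dimethyl)silyl]oxy}methyl)furan-2-yl]propan-1-ol | CC[C@H](O)c1ccc(CO[Si](C)(C)C(C)(C)C)o1
A2 | alternative 1 | (2S)-6-({[tert-butyl(dimethyl)silyl]oxy}methyl)-2-ethyl-6-hydroxy-2H-pyran-3(6H)-one (hemiketal centre as drawn) | CC[C@@H]1O[C@](O)(CO[Si](C)(C)C(C)(C)C)C=CC1=O
A3 | alternative 2 | (5S,6S)-5-ethyl-6-{(E)-2-[(4-methoxyphenyl)methoxy]ethenyl}-1,4-dioxan-2-one | O=C1CO[C@@H](CC)[C@H](/C=C/OCc2ccc(OC)cc2)O1
A4 | alternative 2 | cis-6-ethyl-3-[(4-methoxyphenyl)methoxy]-3,6-dihydro-2H-pyran-2-carboxylic acid | OC(=O)[C@H]1O[C@@H](CC)C=C[C@H]1OCc1ccc(OC)cc1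
A5 | alternative 3 | (1R)-1-[(2S,4S,5R)-4-bromo-5-({[tert-butyl(diphenyl)silyl]oxy}methyl)oxolan-2-yl]propan-1-ol | CC(C)(C)[Si](c1ccccc1)(c1ccccc1)OC[C@H]1O[C@H]([C@H](O)CC)C[C@@H]1Br
A6 | alternative 3 | tert-butyl{[(2R,3S,5R,6S)-3,5-dibromo-6-ethyloxan-2-yl]methoxy}diphenylsilane | CC(C)(C)[Si](c1ccccc1)(c1ccccc1)OC[C@H]1O[C@@H](CC)[C@H](Br)C[C@@H]1Br
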